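**Strategy.** Everything rests on cutting the C2–C3 bond of the dihydrofuran ring (ring B) while tying the C3 oxygen to the acrolein carbon, raised to the carboxyl level, in a temporary lactone (ring C). The feature used is that the oxygen on C3 and the formyl carbon of the propenal unit on C2 lie on the same face of ring B in a 1,4-relationship (O–C3–C2–Cα–CHO). One ligand-controlled chromium allylation of an aldehyde forms C2–C3, closes rings B and C and sets both ring stereocentres. Its precursor is an aryl enol ether: an ethyl 2-(bromomethyl)-3-aryloxyacrylate whose aryl ring (ring A) carries an ortho formyl group and, para to the ether oxygen, the silyl-protected (R)-1-hydroxyethyl chain.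

Key step: step 8

Remark on the chemistry: compounds 9–12 are drawn with the expected enol-ether geometry (bromine or aryloxy trans to the ester). This geometry has no bearing on the outcome, because it is lost in the equilibrating allylchromium of step 8. The sense of induction of the ligand in step 8 has to be checked on first use; the (R)-ligand is taken if the (S)-ligand gives the opposite sense.

**Step 1**
Reactants: 1 4-hydroxyacetophenone
Product: 2 1-[4-(tert-butyldimethylsilyloxy)phenyl]ethanone
Conditions: TBSCl, imidazole, DMF, rt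
Reagents that add atoms: tert-butyldimethylsilyl chloride, CC(C)(C)[Si](C)(C)Cl
Why: Silyl ether formation at the phenol removes the acidic O–H that would consume borane and bind the catalyst in the next step, and no stereocentre is involved.

**Step 2**
Reactants: 2 1-[4-(tert-butyldimethylsilyloxy)phenyl]ethanone
Product: 3 (1R)-1-[4-(tert-butyldimethylsilyloxy)phenyl]ethanol
Conditions: (S)-2-methyl-CBS-oxazaborolidine (10 mol%), BH3·SMe2, THF, −20 °C; MeOH quench
Reagents that add atoms: none
Why: Corey–Bakshi–Shibata reduction, in which the (S)-oxazaborolidine holds borane and the ketone so that hydride reaches the Si face with the aryl group as the large substituent, which sets the (R)-carbinol in the sense established for aryl methyl ketones.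

**Step 3**
Reactants: 3 (1R)-1-[4-(tert-butyldimethylsilyloxy)phenyl]ethanol
Product: 5 4-[(1R)-1-(tert-butyldimethylsilyloxy)ethyl]phenol, via bis-silyl ether 4 (not isolated)
Conditions: TBSCl, imidazole, DMF, rt; then K2CO3, MeOH, rt
Reagents that add atoms: tert-butyldimethylsilyl chloride, CC(C)(C)[Si](C)(C)Cl
Why: Silyl ether formation on the secondary alcohol followed by base-mediated methanolysis, which cleaves only the aryl silyl ether because phenoxide is by far the better leaving group, frees the phenol without touching the stereocentre.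

**Step 4**
Reactants: 5 4-[(1R)-1-(tert-butyldimethylsilyloxy)ethyl]phenol
Product: 6 2-hydroxy-5-[(1R)-1-(tert-butyldimethylsilyloxy)ethyl]benzaldehyde
Conditions: MgCl2, Et3N, (CH2O)n, THF, reflux; aqueous citric acid work-up
Reagents that add atoms: formaldehyde (as paraformaldehyde), C=O
Why: Magnesium-mediated ortho-formylation of a phenol, in which the magnesium phenoxide delivers formaldehyde to the free ortho position (the para position is blocked) and a second formaldehyde oxidises the resulting benzylic alkoxide to the aldehyde by hydride transfer.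

**Step 5**
Reactants: 7 ethyl 2-(hydroxymethyl)acrylate
Product: 9 ethyl (E)-3-bromo-2-(hydroxymethyl)prop-2-enoate, via dibromide 8 (not isolated)
Conditions: Br2, CH2Cl2, 0 °C → rt; then Et3N, 0 °C → rt
Reagents that add atoms: bromine, BrBr
Why: Bromine addition to the acrylate and E2 dehydrobromination, in which the tertiary bromide leaves with a hydrogen of the more acidic CH2Br group, the same bromination–elimination that turns methacrylates into 3-bromo-2-methylacrylates.

**Step 6**
Reactants: 6 2-hydroxy-5-[(1R)-1-(tert-butyldimethylsilyloxy)ethyl]benzaldehyde; 9 ethyl (E)-3-bromo-2-(hydroxymethyl)prop-2-enoate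
Product: 10 ethyl (E)-3-[2-formyl-4-[(1R)-1-(tert-butyldimethylsilyloxy)ethyl]phenoxy]-2-(hydroxymethyl)prop-2-enoate
Conditions: Cs2CO3, DMF, 50 °C
Reagents that add atoms: 9 ethyl (E)-3-bromo-2-(hydroxymethyl)prop-2-enoate, CCOC(=O)/C(CO)=C/Br
Why: Nucleophilic vinylic substitution by addition–elimination of the phenoxide at the β-carbon of the bromoacrylate, which is the only electrophilic site because the allylic carbon still carries a hydroxyl and not a halide.

**Step 7**
Reactants: 10 ethyl (E)-3-[2-formyl-4-[(1R)-1-(tert-butyldimethylsilyloxy)ethyl]phenoxy]-2-(hydroxymethyl)prop-2-enoate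
Product: 12 ethyl (Z)-2-(bromomethyl)-3-[2-formyl-4-[(1R)-1-(tert-butyldimethylsilyloxy)ethyl]phenoxy]prop-2-enoate, via allylic mesylate 11 (not isolated)
Conditions: MsCl, Et3N, CH2Cl2, −30 °C; then LiBr, THF, −30 → 0 °C; used at once
Reagents that add atoms: lithium bromide, [Li+].[Br-]
Why: Sulfonylation of the primary allylic alcohol and Finkelstein-type SN2 displacement by bromide under cold, nearly neutral conditions leave the aldehyde, the enol ether and the silyl ether untouched.

**Step 8**
Reactants: 12 ethyl (Z)-2-(bromomethyl)-3-[2-formyl-4-[(1R)-1-(tert-butyldimethylsilyloxy)ethyl]phenoxy]prop-2-enoate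
Product: 14 (3aR,8bR)-7-[(1R)-1-(tert-butyldimethylsilyloxy)ethyl]-3-methylidene-3a,8b-dihydrofuro[3,2-b][1]benzofuran-2(3H)-one, via chromium alkoxide of hydroxy ester 13 (not isolated)
Conditions: CrCl2 (4 equiv), (S)-N-[2-(4-isopropyl-4,5-dihydro-1,3-oxazol-2-yl)-6-methylphenyl]methanesulfonamide (4.4 equiv), Et3N (4.4 equiv), THF, rt; then 12 added slowly (final 0.01 M), rt; aqueous NH4Cl work-up
Reagents that add atoms: none
Why: Proposed new method: two equivalents of ligand-bound divalent chromium reduce the C–Br bond of 12 to a trivalent allylchromium that equilibrates between its CH2-bound and aryloxy-carbon-bound σ forms and adds through the aryloxy-bearing carbon to the ortho aldehyde in a closed six-membered transition state, forming C2–C3, after which the chromium alkoxide 13 displaces ethoxide from the neighbouring ester to give lactone 14. The closest known reaction type is the chromium-mediated 2-(alkoxycarbonyl)allylation of aldehydes (Nozaki–Hiyama–Kishi type) to α-methylene-γ-butyrolactones, which is known between two molecules, in ring-forming form and under chiral-ligand control, but not with an aryloxy group on the attacking allyl carbon. Ring B closes by 5-exo-trig attack of that carbon on the carbonyl group, and ring C closes by 5-exo-trig acyl substitution. The C3 configuration is set by the chiral sulfonamide–oxazoline ligand on chromium, which selects the aldehyde face because the remote side-chain centre gives no bias, and C2 is set relative to C3 by the compact bicyclic transition state. The step needs attack through the substituted allyl terminus and a cis C2/C3 relationship: the three-atom O1–C7a–C3a tether permits only the five-membered closure, and a trans hydroxy ester cannot bridge two five-membered rings, so it would remain as a separable open ester while only the cis isomer becomes 14. Slow addition to excess reagent keeps the bromide dilute and suppresses addition between two molecules, and the silyl ether is inert to chromium reagents.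

**Step 9**
Reactants: 14 (3aR,8bR)-7-[(1R)-1-(tert-butyldimethylsilyloxy)ethyl]-3-methylidene-3a,8b-dihydrofuro[3,2-b][1]benzofuran-2(3H)-one
Product: 15 (2R,3R)-5-[(1R)-1-(tert-butyldimethylsilyloxy)ethyl]-2-(3-hydroxyprop-1-en-2-yl)-2,3-dihydro-1-benzofuran-3-ol
Conditions: i-Bu2AlH (4 equiv), CH2Cl2, −78 → 0 °C; Rochelle salt work-up
Reagents that add atoms: none
Why: Hydride reduction of the lactone by 1,2-addition, through the lactol, opens ring C to the allylic alcohol and the C3 alcohol without breaking any bond at a stereocentre.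

**Step 10**
Reactants: 15 (2R,3R)-5-[(1R)-1-(tert-butyldimethylsilyloxy)ethyl]-2-(3-hydroxyprop-1-en-2-yl)-2,3-dihydro-1-benzofuran-3-ol
Product: 16 (2R,3R)-5-[(1R)-1-(tert-butyldimethylsilyloxy)ethyl]-2-[3-(triethylsilyloxy)prop-1-en-2-yl]-2,3-dihydro-1-benzofuran-3-ol
Conditions: TESCl (1.05 equiv), imidazole, CH2Cl2, −40 °C
Reagents that add atoms: chlorotriethylsilane, CC[Si](Cl)(CC)CC
Why: Chemoselective silylation, because the unhindered primary allylic hydroxyl reacts much faster at low temperature than the secondary benzylic C3 hydroxyl flanked by the C2 substituent.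

**Step 11**
Reactants: 16 (2R,3R)-5-[(1R)-1-(tert-butyldimethylsilyloxy)ethyl]-2-[3-(triethylsilyloxy)prop-1-en-2-yl]-2,3-dihydro-1-benzofuran-3-ol; 17 isovaleryl chloride
Product: 18 (2R,3R)-5-[(1R)-1-(tert-butyldimethylsilyloxy)ethyl]-2-[3-(triethylsilyloxy)prop-1-en-2-yl]-2,3-dihydro-1-benzofuran-3-yl 3-methylbutanoate
Conditions: pyridine, DMAP (cat.), CH2Cl2, 0 °C → rt
Reagents that add atoms: 17 isovaleryl chloride, CC(C)CC(=O)Cl
Why: DMAP-catalysed acylation of the only free hydroxyl proceeds with retention at C3 because the C–O bond is not broken.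

**Step 12**
Reactants: 18 (2R,3R)-5-[(1R)-1-(tert-butyldimethylsilyloxy)ethyl]-2-[3-(triethylsilyloxy)prop-1-en-2-yl]-2,3-dihydro-1-benzofuran-3-yl 3-methylbutanoate
Product: 19 (2R,3R)-5-[(1R)-1-(tert-butyldimethylsilyloxy)ethyl]-2-(3-hydroxyprop-1-en-2-yl)-2,3-dihydro-1-benzofuran-3-yl 3-methylbutanoate
Conditions: PPTS (0.2 equiv), MeOH/CH2Cl2, 0 °C
Reagents that add atoms: none
Why: Mild acid-catalysed methanolysis cleaves the primary triethylsilyl ether far faster than the secondary tert-butyldimethylsilyl ether (graded silyl ether lability), and the esters are inert to it.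

**Step 13**
Reactants: 19 (2R,3R)-5-[(1R)-1-(tert-butyldimethylsilyloxy)ethyl]-2-(3-hydroxyprop-1-en-2-yl)-2,3-dihydro-1-benzofuran-3-yl 3-methylbutanoate
Product: 20 (2R,3R)-5-[(1R)-1-(tert-butyldimethylsilyloxy)ethyl]-2-(3-oxoprop-1-en-2-yl)-2,3-dihydro-1-benzofuran-3-yl 3-methylbutanoate
Conditions: MnO2 (excess), CH2Cl2, rt
Reagents that add atoms: none
Why: Allylic alcohol oxidation with MnO2 under neutral heterogeneous conditions gives the enal while the two benzylic oxygens stay blocked as ester and silyl ether.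

**Step 14**
Reactants: 20 (2R,3R)-5-[(1R)-1-(tert-butyldimethylsilyloxy)ethyl]-2-(3-oxoprop-1-en-2-yl)-2,3-dihydro-1-benzofuran-3-yl 3-methylbutanoate
Product: 21 (2R,3R)-5-[(1R)-1-hydroxyethyl]-2-(3-oxoprop-1-en-2-yl)-2,3-dihydro-1-benzofuran-3-yl 3-methylbutanoate
Conditions: n-Bu4NF, AcOH (1:1), THF, 0 °C → rt
Reagents that add atoms: none
Why: Fluoride-mediated desilylation buffered with acetic acid frees the benzylic alcohol by attack at silicon, so the C–O bond and its configuration are kept and no free base meets the enal or the ester.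

**Step 15**
Reactants: 21 (2R,3R)-5-[(1R)-1-hydroxyethyl]-2-(3-oxoprop-1-en-2-yl)-2,3-dihydro-1-benzofuran-3-yl 3-methylbutanoate; 22 (2R)-2-methylbutanoic acid
Product: 23 (1R)-1-[(2R,3R)-3-(3-methylbutanoyloxy)-2-(3-oxoprop-1-en-2-yl)-2,3-dihydro-1-benzofuran-5-yl]ethyl (2R)-2-methylbutanoate
Conditions: EDC·HCl, DMAP (cat.), CH2Cl2, 0 °C → rt
Reagents that add atoms: 22 (2R)-2-methylbutanoic acid, CC[C@@H](C)C(=O)O
Why: Steglich-type carbodiimide esterification acylates the alcohol oxygen, so the carbinol configuration is retained, and the cold conditions with little DMAP should keep the α-centre of the acid intact.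

**Compound list**

1 | 4-hydroxyacetophenone | CC(=O)c1ccc(O)cc1 | starting material
2 | 1-[4-(tert-butyldimethylsilyloxy)phenyl]ethanone | CC(=O)c1ccc(O[Si](C)(C)C(C)(C)C)cc1 | intermediate
3 | (1R)-1-[4-(tert-butyldimethylsilyloxy)phenyl]ethanol | CC(C)(C)[Si](C)(C)Oc1ccc([C@@H](C)O)cc1 | intermediate
4 | tert-butyl-[4-[(1R)-1-(tert-butyldimethylsilyloxy)ethyl]phenoxy]dimethylsilane (bis-silyl ether, not isolated) | CC(C)(C)[Si](C)(C)Oc1ccc([C@@H](C)O[Si](C)(C)C(C)(C)C)cc1 | intermediate
5 | 4-[(1R)-1-(tert-butyldimethylsilyloxy)ethyl]phenol | Oc1ccc([C@@H](C)O[Si](C)(C)C(C)(C)C)cc1 | intermediate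
6 | 2-hydroxy-5-[(1R)-1-(tert-butyldimethylsilyloxy)ethyl]benzaldehyde | O=Cc1cc([C@@H](C)O[Si](C)(C)C(C)(C)C)ccc1O | intermediate
7 | ethyl 2-(hydroxymethyl)acrylate | C=C(CO)C(=O)OCC | starting material
8 | ethyl 2,3-dibromo-2-(hydroxymethyl)propanoate (racemic, not isolated) | CCOC(=O)C(Br)(CO)CBr | intermediate
9 | ethyl (E)-3-bromo-2-(hydroxymethyl)prop-2-enoate | CCOC(=O)/C(CO)=C/Br | intermediate
10 | ethyl (E)-3-[2-formyl-4-[(1R)-1-(tert-butyldimethylsilyloxy)ethyl]phenoxy]-2-(hydroxymethyl)prop-2-enoate | CCOC(=O)/C(CO)=C/Oc1ccc([C@@H](C)O[Si](C)(C)C(C)(C)C)cc1C=O | intermediate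
11 | ethyl (E)-3-[2-formyl-4-[(1R)-1-(tert-butyldimethylsilyloxy)ethyl]phenoxy]-2-[(methylsulfonyloxy)methyl]prop-2-enoate (not isolated) | CCOC(=O)/C(COS(C)(=O)=O)=C/Oc1ccc([C@@H](C)O[Si](C)(C)C(C)(C)C)cc1C=O | intermediate
12 | ethyl (Z)-2-(bromomethyl)-3-[2-formyl-4-[(1R)-1-(tert-butyldimethylsilyloxy)ethyl]phenoxy]prop-2-enoate | CCOC(=O)/C(CBr)=C/Oc1ccc([C@@H](C)O[Si](C)(C)C(C)(C)C)cc1C=O | intermediate
13 | ethyl 2-[(2R,3R)-3-hydroxy-5-[(1R)-1-(tert-butyldimethylsilyloxy)ethyl]-2,3-dihydro-1-benzofuran-2-yl]prop-2-enoate (formed as its chromium alkoxide, not isolated) | CCOC(=O)C(=C)[C@H]1Oc2ccc([C@@H](C)O[Si](C)(C)C(C)(C)C)cc2[C@H]1O | intermediate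
14 | (3aR,8bR)-7-[(1R)-1-(tert-butyldimethylsilyloxy)ethyl]-3-methylidene-3a,8b-dihydrofuro[3,2-b][1]benzofuran-2(3H)-one | C=C1[C@H]2Oc3ccc([C@@H](C)O[Si](C)(C)C(C)(C)C)cc3[C@H]2OC1=O | intermediate
15 | (2R,3R)-5-[(1R)-1-(tert-butyldimethylsilyloxy)ethyl]-2-(3-hydroxyprop-1-en-2-yl)-2,3-dihydro-1-benzofuran-3-ol | C=C(CO)[C@H]1Oc2ccc([C@@H](C)O[Si](C)(C)C(C)(C)C)cc2[C@H]1O | intermediate
16 | (2R,3R)-5-[(1R)-1-(tert-butyldimethylsilyloxy)ethyl]-2-[3-(triethylsilyloxy)prop-1-en-2-yl]-2,3-dihydro-1-benzofuran-3-ol | C=C(CO[Si](CC)(CC)CC)[C@H]1Oc2ccc([C@@H](C)O[Si](C)(C)C(C)(C)C)cc2[C@H]1O | intermediate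
17 | isovaleryl chloride (3-methylbutanoyl chloride) | CC(C)CC(=O)Cl | starting material
18 | (2R,3R)-5-[(1R)-1-(tert-butyldimethylsilyloxy)ethyl]-2-[3-(triethylsilyloxy)prop-1-en-2-yl]-2,3-dihydro-1-benzofuran-3-yl 3-methylbutanoate | C=C(CO[Si](CC)(CC)CC)[C@H]1Oc2ccc([C@@H](C)O[Si](C)(C)C(C)(C)C)cc2[C@H]1OC(=O)CC(C)C | intermediate
19 | (2R,3R)-5-[(1R)-1-(tert-butyldimethylsilyloxy)ethyl]-2-(3-hydroxyprop-1-en-2-yl)-2,3-dihydro-1-benzofuran-3-yl 3-methylbutanoate | C=C(CO)[C@H]1Oc2ccc([C@@H](C)O[Si](C)(C)C(C)(C)C)cc2[C@H]1OC(=O)CC(C)C | intermediate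
20 | (2R,3R)-5-[(1R)-1-(tert-butyldimethylsilyloxy)ethyl]-2-(3-oxoprop-1-en-2-yl)-2,3-dihydro-1-benzofuran-3-yl 3-methylbutanoate | C=C(C=O)[C@H]1Oc2ccc([C@@H](C)O[Si](C)(C)C(C)(C)C)cc2[C@H]1OC(=O)CC(C)C | intermediate
21 | (2R,3R)-5-[(1R)-1-hydroxyethyl]-2-(3-oxoprop-1-en-2-yl)-2,3-dihydro-1-benzofuran-3-yl 3-methylbutanoate | C=C(C=O)[C@H]1Oc2ccc([C@@H](C)O)cc2[C@H]1OC(=O)CC(C)C | intermediate
22 | (2R)-2-methylbutanoic acid | CC[C@@H](C)C(=O)O | starting material
23 | (1R)-1-[(2R,3R)-3-(3-methylbutanoyloxy)-2-(3-oxoprop-1-en-2-yl)-2,3-dihydro-1-benzofuran-5-yl]ethyl (2R)-2-methylbutanoate | C=C(C=O)[C@H]1Oc2ccc([C@@H](C)OC(=O)[C@H](C)CC)cc2[C@H]1OC(=O)CC(C)C | target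

**Total step count:** 15 steps. **Longest linear sequence:** 14 steps (steps 1–4 and 6–15, from 1 to 23).

**The three steps most likely to fail**

Step 8 (Proposed new method). The allylchromium may be lost by protonation or by addition between two molecules. The ligand may also discriminate the aldehyde faces poorly on this new substrate class, or the labile bromide may ionise before it is reduced. The fallback uses known chemistry, sets out from 6 and comes back at 14. Phenol 6 is added to ethyl propiolate (C#CC(=O)OCC; N-methylmorpholine cat., CH2Cl2, rt) to give ethyl (E)-3-[2-formyl-4-[(1R)-1-(tert-butyldimethylsilyloxy)ethyl]phenoxy]prop-2-enoate F1. An intramolecular Stetter reaction (thiazolium salt, Et3N, dioxane, 70 °C) should close ring B to ethyl 2-[5-[(1R)-1-(tert-butyldimethylsilyloxy)ethyl]-3-oxo-2,3-dihydro-1-benzofuran-2-yl]acetate F2. Transfer hydrogenation with RuCl[(S,S)-TsDPEN](p-cymene) in HCO2H/Et3N under dynamic kinetic resolution (C2 epimerises through the enol and hydride adds anti to the C2 substituent) should give ethyl 2-[(2R,3R)-3-hydroxy-5-[(1R)-1-(tert-butyldimethylsilyloxy)ethyl]-2,3-dihydro-1-benzofuran-2-yl]acetate F3. The catalyst enantiomer is chosen by analogy with its sense for 1-indanone. F3 lactonises on standing or with a trace of PPTS to (3aR,8bR)-7-[(1R)-1-(tert-butyldimethylsilyloxy)ethyl]-3a,8b-dihydrofuro[3,2-b][1]benzofuran-2(3H)-one F4. Methylenation through the lithium enolate (LiN(SiMe3)2, THF, −78 °C, kept cold to avoid β-loss of the aryloxide) and Eschenmoser's salt gives the 3-[(dimethylamino)methyl] lactone F5. This is quaternised with MeI to the trimethylammonium iodide F6 and eliminated with NaHCO3 to 14.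

Step 6. Addition–elimination at the hindered, α-substituted β-carbon may be slow, so that base-induced self-condensation of 9 through its free hydroxyl, or degradation of the aldehyde, overtakes the coupling. The fallback sets out from 6, comes back at 10, and needs neither 9 nor step 5. Phenol 6 is added to ethyl propiolate as above to give ethyl (E)-3-[2-formyl-4-[(1R)-1-(tert-butyldimethylsilyloxy)ethyl]phenoxy]prop-2-enoate F7 (the same structure as F1). Bromine adds to the electron-rich enol ether double bond (Br2, CH2Cl2, −78 °C) to give ethyl 2,3-dibromo-3-[2-formyl-4-[(1R)-1-(tert-butyldimethylsilyloxy)ethyl]phenoxy]propanoate F8. Et3N removes the acidic α-hydrogen with loss of the β-bromide to give ethyl (Z)-2-bromo-3-[2-formyl-4-[(1R)-1-(tert-butyldimethylsilyloxy)ethyl]phenoxy]prop-2-enoate F9. A Stille coupling with Bu3SnCH2OH (Pd(PPh3)4, dioxane, 90 °C) then puts the hydroxymethyl carbon in place with retention and gives 10.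

Step 14. Fluoride meets the enal and two acyloxy groups, so conjugate addition, acyl migration or ionisation of the electron-rich benzylic alcohol may erode the material. The fallback sets out from 18 and comes back at 21. Both silyl ethers are removed before any enal exists (n-Bu4NF/AcOH, THF) to give (2R,3R)-5-[(1R)-1-hydroxyethyl]-2-(3-hydroxyprop-1-en-2-yl)-2,3-dihydro-1-benzofuran-3-yl 3-methylbutanoate F10. Only the primary allylic alcohol is then oxidised with catalytic TEMPO and PhI(OAc)2 (CH2Cl2, rt), relying on the preference of the oxoammonium oxidant for primary over secondary alcohols, to give 21.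

**Further compounds**

F1 | step 8 | ethyl (E)-3-[2-formyl-4-[(1R)-1-(tert-butyldimethylsilyloxy)ethyl]phenoxy]prop-2-enoate | CCOC(=O)/C=C/Oc1ccc([C@@H](C)O[Si](C)(C)C(C)(C)C)cc1C=O
F2 | step 8 | ethyl 2-[5-[(1R)-1-(tert-butyldimethylsilyloxy)ethyl]-3-oxo-2,3-dihydro-1-benzofuran-2-yl]acetate (both C2 epimers) | CCOC(=O)CC1Oc2ccc([C@@H](C)O[Si](C)(C)C(C)(C)C)cc2C1=O
F3 | step 8 | ethyl 2-[(2R,3R)-3-hydroxy-5-[(1R)-1-(tert-butyldimethylsilyloxy)ethyl]-2,3-dihydro-1-benzofuran-2-yl]acetate | CCOC(=O)C[C@H]1Oc2ccc([C@@H](C)O[Si](C)(C)C(C)(C)C)cc2[C@H]1O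
F4 | step 8 | (3aR,8bR)-7-[(1R)-1-(tert-butyldimethylsilyloxy)ethyl]-3a,8b-dihydrofuro[3,2-b][1]benzofuran-2(3H)-one | O=C1C[C@H]2Oc3ccc([C@@H](C)O[Si](C)(C)C(C)(C)C)cc3[C@H]2O1
F5 | step 8 | (3aR,8bR)-3-[(dimethylamino)methyl]-7-[(1R)-1-(tert-butyldimethylsilyloxy)ethyl]-3a,8b-dihydrofuro[3,2-b][1]benzofuran-2(3H)-one | CN(C)CC1[C@H]2Oc3ccc([C@@H](C)O[Si](C)(C)C(C)(C)C)cc3[C@H]2OC1=O
F6 | step 8 | trimethylammonium iodide of F5 | C[N+](C)(C)CC1[C@H]2Oc3ccc([C@@H](C)O[Si](C)(C)C(C)(C)C)cc3[C@H]2OC1=O.[I-]
F7 | step 6 | ethyl (E)-3-[2-formyl-4-[(1R)-1-(tert-butyldimethylsilyloxy)ethyl]phenoxy]prop-2-enoate | CCOC(=O)/C=C/Oc1ccc([C@@H](C)O[Si](C)(C)C(C)(C)C)cc1C=O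
F8 | step 6 | ethyl 2,3-dibromo-3-[2-formyl-4-[(1R)-1-(tert-butyldimethylsilyloxy)ethyl]phenoxy]propanoate | CCOC(=O)C(Br)C(Br)Oc1ccc([C@@H](C)O[Si](C)(C)C(C)(C)C)cc1C=O
F9 | step 6 | ethyl (Z)-2-bromo-3-[2-formyl-4-[(1R)-1-(tert-butyldimethylsilyloxy)ethyl]phenoxy]prop-2-enoate | CCOC(=O)/C(Br)=C/Oc1ccc([C@@H](C)O[Si](C)(C)C(C)(C)C)cc1C=O
F10 | step 14 | (2R,3R)-5-[(1R)-1-hydroxyethyl]-2-(3-hydroxyprop-1-en-2-yl)-2,3-dihydro-1-benzofuran-3-yl 3-methylbutanoate | C=C(CO)[C@H]1Oc2ccc([C@@H](C)O)cc2[C@H]1OC(=O)CC(C)C
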